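**Strategy.** The oxolane ring of the target (ring O, the anisyl-bearing CH, the tertiary carbinol C, the spiro C and the adjacent enol-ether C of the dienone) carries a tertiary alcohol beside an aryl ketone, an α-ketol. This array is traced back to its ketol isomer, a six-membered 3-aryl-3-hydroxychroman-4-one ring annulated onto a (2S)-flavan by a carbene-catalysed crossed benzoin. In the key step a 1,2-shift of the O-bearing benzylic carbon from the carbinol carbon to the ketone carbon contracts this pyranone to the dihydrofuran and unveils the 2-hydroxyaryl ketone. Its phenol then closes the chromanone ring by oxidative dearomatisation of the flavan phenol, which sets the spiro centre.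

Key step: step 11

Remark: (2S)-isosakuranetin (1) is taken as an enantiopure commercial flavanone; locants are flavan locants for 1–8 (O1, C2, C5–C8a); in 15–17 the new ring is numbered O7, C8 (anisyl-bearing), C9, C10, with fusion carbons C6a/C10a in 15 and 16 and C6a/C9a in 17; the enantiomer of the triazolium salt that gives 15 in step 9 is chosen by trial.

Step 1
Reactants: 1 (2S)-isosakuranetin
Product: 4 (2S)-2-(4-methoxyphenyl)chroman-5,7-diol, via bis(ethyl carbonate) 2 (not isolated), via 7-O-ethoxycarbonyl flavan 3 (not isolated)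
Conditions: ClCO2Et (2.2 equiv), Et3N, THF, 0 °C; then NaBH4, H2O, 0 °C to rt; then aq NaOH, rt; acidify
Reagents that add atoms: none
Why: NaBH4 reduces the ketone of the bis-carbonate, the C4 alkoxide takes over the neighbouring 5-O-carbonate and leaves as ethyl carbonate to give an ortho-quinone methide that is reduced again to the methylene group (known deoxygenation of ortho-hydroxyaryl ketones), hydroxide removes the 7-O-carbonate, and C2 is not touched under these cold, weakly basic conditions.

Step 2
Reactants: 4 (2S)-2-(4-methoxyphenyl)chroman-5,7-diol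
Product: 5 (2S)-5,7-bis(benzyloxy)-2-(4-methoxyphenyl)chroman
Conditions: BnBr (2.4 equiv), K2CO3, DMF, rt
Reagents that add atoms: benzyl bromide, BrCc1ccccc1
Why: Williamson etherification of both phenols, which masks them for the formylation and leaves C2 untouched.

Step 3
Reactants: 5 (2S)-5,7-bis(benzyloxy)-2-(4-methoxyphenyl)chroman
Product: 7 (2S)-5,7-bis(benzyloxy)-2-(4-methoxyphenyl)chroman-8-carbaldehyde, via aryl iminium chloride 6 (not isolated)
Conditions: POCl3 (1.5 equiv), DMF, 0 to 50 °C; then aq NaOAc, rt
Reagents that add atoms: N,N-dimethylformamide, CN(C)C=O; water, O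
Why: Vilsmeier–Haack formylation of the phloroglucinol-type ring, expected at C8 (next to the ring oxygen, the site that electrophiles such as NBS choose in 5,7-di-O-alkylflavans) rather than at C6 between the two benzyloxy groups.

Step 4
Reactants: 7 (2S)-5,7-bis(benzyloxy)-2-(4-methoxyphenyl)chroman-8-carbaldehyde
Product: 8 (2S)-5-(benzyloxy)-7-hydroxy-2-(4-methoxyphenyl)chroman-8-carbaldehyde
Conditions: BCl3 (1.1 equiv), CH2Cl2, −78 °C; then MeOH, aq NaHCO3
Reagents that add atoms: none
Why: Chelation-controlled dealkylation, in which BCl3 bound to the aldehyde oxygen cleaves only the ortho 7-O-benzyl ether at low temperature (chloride attacks the primary benzyl carbon faster than the ring C2–O1 bond), so the 5-O-benzyl ether and the flavan ring should survive.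

Step 5
Reactants: 9 3,5-dimethoxyphenol; 10 4-methoxyphenylacetic acid
Product: 11 1-(2-hydroxy-4,6-dimethoxyphenyl)-2-(4-methoxyphenyl)ethan-1-one
Conditions: BF3·OEt2 (neat), 85 °C; then aq NaOAc
Reagents that add atoms: none
Why: BF3-mediated Friedel–Crafts acylation (aryl ester, then Fries shift) ortho to the phenol, the standard deoxybenzoin synthesis used for isoflavones, which should give the chelated 2-hydroxy ketone.

Step 6
Reactants: 11 1-(2-hydroxy-4,6-dimethoxyphenyl)-2-(4-methoxyphenyl)ethan-1-one
Product: 12 1-[2-(benzyloxy)-4,6-dimethoxyphenyl]-2-(4-methoxyphenyl)ethan-1-one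
Conditions: BnBr, K2CO3, acetone, reflux
Reagents that add atoms: benzyl bromide, BrCc1ccccc1
Why: Williamson etherification of the chelated phenol (carbonate is too weak to alkylate the α-carbon), which prevents later intramolecular O-alkylation to a benzofuranone.

Step 7
Reactants: 12 1-[2-(benzyloxy)-4,6-dimethoxyphenyl]-2-(4-methoxyphenyl)ethan-1-one
Product: 13 rac-1-[2-(benzyloxy)-4,6-dimethoxyphenyl]-2-bromo-2-(4-methoxyphenyl)ethan-1-one
Conditions: CuBr2 (2.1 equiv), EtOAc–CHCl3, reflux
Reagents that add atoms: copper dibromide, Br[Cu]Br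
Why: Selective α-bromination of the ketone through its copper enolate at the doubly activated benzylic position (King–Ostrum bromination); the new centre is racemic and labile, which step 9 uses.

Step 8
Reactants: 8 (2S)-5-(benzyloxy)-7-hydroxy-2-(4-methoxyphenyl)chroman-8-carbaldehyde; 13 rac-1-[2-(benzyloxy)-4,6-dimethoxyphenyl]-2-bromo-2-(4-methoxyphenyl)ethan-1-one
Product: 14 keto aldehyde (epimer mixture at the new ether carbon)
Conditions: K2CO3, acetone, rt
Reagents that add atoms: none
Why: Williamson O-alkylation of the chelated 7-phenoxide by the activated secondary α-bromo ketone; the ether carbon forms as an epimer mixture that stays epimerisable.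

Step 9
Reactants: 14 keto aldehyde (epimer mixture at the new ether carbon)
Product: 15 (2S,8S,9R)-5-(benzyloxy)-9-[2-(benzyloxy)-4,6-dimethoxyphenyl]-9-hydroxy-2,8-bis(4-methoxyphenyl)-3,4,8,9-tetrahydro-2H,10H-pyrano[2,3-f]chromen-10-one
Conditions: cis-2-(pentafluorophenyl)-5a,10b-dihydro-4H,6H-indeno[2,1-b][1,2,4]triazolo[4,3-d][1,4]oxazin-2-ium tetrafluoroborate (20 mol %, the enantiomer that gives the 8S,9R ketol), DBU (1.0 equiv), toluene, 25 °C
Reagents that add atoms: none
Why: NHC-catalysed intramolecular crossed aldehyde–ketone benzoin (the known route to 3-hydroxychroman-4-ones), in which the Breslow intermediate of the aryl aldehyde adds to the ketone while DBU equilibrates the acidic α-aryloxy centre, so the chiral carbene should select one epimer and one ketone face (dynamic kinetic resolution) and give the 8S,9R product with the two aryl groups trans and the 9-OH cis to the anisyl group.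

Step 10
Reactants: 15 (2S,8S,9R)-bis(benzyl ether) ketol
Product: 16 (2S,8S,9R)-5,9-dihydroxy-9-(2-hydroxy-4,6-dimethoxyphenyl)-2,8-bis(4-methoxyphenyl)-3,4,8,9-tetrahydro-2H,10H-pyrano[2,3-f]chromen-10-one
Conditions: H2 (1 atm), Pd/C (10 wt % palladium on carbon), EtOAc, rt
Reagents that add atoms: none
Why: Hydrogenolysis of the two primary aryl benzyl ethers, which should be cleaved much faster than the hindered secondary ring C–O bonds, the tertiary alcohol or the aryl ketone.

Step 11
Reactants: 16 (2S,8S,9R)-3-aryl-3-hydroxychroman-4-one type ketol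
Product: 17 [(2S,8S,9S)-5,9-dihydroxy-2,8-bis(4-methoxyphenyl)-3,4,8,9-tetrahydro-2H-furo[2,3-h]chromen-9-yl](2-hydroxy-4,6-dimethoxyphenyl)methanone
Conditions: Sc(OTf)3 (10 mol %), ClCH2CH2Cl, 50 °C
Reagents that add atoms: none
Why: Trivalent scandium binds the C9 hydroxyl and the C10 carbonyl oxygen in an s-cis five-membered chelate, and C8 (the electron-rich benzylic carbon carrying O7 and the anisyl group) migrates suprafacially from C9 to C10 while the C9–O bond becomes the new ketone. The closest known reaction is the α-ketol (acyloin) rearrangement with ring contraction, as in D-homosteroid ketols and the ketol shift of the aglain core to rocaglates. No ring is closed by a nucleophile: the six-membered pyranone ring (O7, C8, C9, C10, C10a, C6a) expels C9 by the 1,2-shift and becomes the five-membered dihydrofuran ring. The migrating carbon keeps its S configuration (retention), and the new carbinol centre is set by the 9R centre through the chelated transition state, which places the hydroxyl cis and the aroyl group trans to the anisyl group. The step needs migration of C8 rather than of the trioxygenated aryl group and a favourable equilibrium: aryl migration would give the isomeric ketol, which contracts by shift of the flavan aryl carbon to the same product with the same configuration, and the product should be favoured by relief of crowding at the quaternary carbinol and by the planar, hydrogen-bonded 2-hydroxyaryl ketone.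

Step 12
Reactants: 17 (2S,8S,9S)-dihydrofuran α-ketol
Product: 18 target CNP0251458.2
Conditions: PhI(OAc)2 (1.05 equiv), (CF3)2CHOH, 0 °C
Reagents that add atoms: none
Why: Oxidative dearomatisation with trivalent iodine, in which the electron-rich flavan phenol (5-OH) is oxidised and its para carbon C9a is captured by the phenol of the aroyl group in a six-membered spiro-etherification; the tether sits on one face of the dihydrofuran, so the spiro centre can only form cis-fused (S).

**Compound list**

1 | (2S)-isosakuranetin, (2S)-5,7-dihydroxy-2-(4-methoxyphenyl)chroman-4-one | COc1ccc(cc1)[C@@H]1CC(=O)c2c(O)cc(O)cc2O1 | starting material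
2 | (2S)-5,7-bis(ethoxycarbonyloxy)-2-(4-methoxyphenyl)chroman-4-one | COc1ccc(cc1)[C@@H]1CC(=O)c2c(OC(=O)OCC)cc(OC(=O)OCC)cc2O1 | intermediate
3 | (2S)-7-(ethoxycarbonyloxy)-2-(4-methoxyphenyl)chroman-5-ol | COc1ccc(cc1)[C@@H]1CCc2c(O)cc(OC(=O)OCC)cc2O1 | intermediate
4 | (2S)-2-(4-methoxyphenyl)chroman-5,7-diol | COc1ccc(cc1)[C@@H]1CCc2c(O)cc(O)cc2O1 | intermediate
5 | (2S)-5,7-bis(benzyloxy)-2-(4-methoxyphenyl)chroman | COc1ccc(cc1)[C@@H]1CCc2c(OCc3ccccc3)cc(OCc3ccccc3)cc2O1 | intermediate
6 | N-{[(2S)-5,7-bis(benzyloxy)-2-(4-methoxyphenyl)chroman-8-yl]methylidene}-N-methylmethanaminium chloride | COc1ccc(cc1)[C@@H]1CCc2c(OCc3ccccc3)cc(OCc3ccccc3)c(C=[N+](C)C)c2O1.[Cl-] | intermediate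
7 | (2S)-5,7-bis(benzyloxy)-2-(4-methoxyphenyl)chroman-8-carbaldehyde | COc1ccc(cc1)[C@@H]1CCc2c(OCc3ccccc3)cc(OCc3ccccc3)c(C=O)c2O1 | intermediate
8 | (2S)-5-(benzyloxy)-7-hydroxy-2-(4-methoxyphenyl)chroman-8-carbaldehyde | COc1ccc(cc1)[C@@H]1CCc2c(OCc3ccccc3)cc(O)c(C=O)c2O1 | intermediate
9 | 3,5-dimethoxyphenol | COc1cc(O)cc(OC)c1 | starting material
10 | 4-methoxyphenylacetic acid | COc1ccc(CC(=O)O)cc1 | starting material
11 | 1-(2-hydroxy-4,6-dimethoxyphenyl)-2-(4-methoxyphenyl)ethan-1-one | COc1ccc(CC(=O)c2c(O)cc(OC)cc2OC)cc1 | intermediate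
12 | 1-[2-(benzyloxy)-4,6-dimethoxyphenyl]-2-(4-methoxyphenyl)ethan-1-one | COc1ccc(CC(=O)c2c(OCc3ccccc3)cc(OC)cc2OC)cc1 | intermediate
13 | rac-1-[2-(benzyloxy)-4,6-dimethoxyphenyl]-2-bromo-2-(4-methoxyphenyl)ethan-1-one | COc1ccc(C(Br)C(=O)c2c(OCc3ccccc3)cc(OC)cc2OC)cc1 | intermediate
14 | (2S)-5-(benzyloxy)-7-{2-[2-(benzyloxy)-4,6-dimethoxyphenyl]-1-(4-methoxyphenyl)-2-oxoethoxy}-2-(4-methoxyphenyl)chroman-8-carbaldehyde, both epimers at the ether carbon | COc1ccc(cc1)[C@@H]1CCc2c(OCc3ccccc3)cc(OC(c3ccc(OC)cc3)C(=O)c3c(OCc4ccccc4)cc(OC)cc3OC)c(C=O)c2O1 | intermediate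
15 | (2S,8S,9R)-5-(benzyloxy)-9-[2-(benzyloxy)-4,6-dimethoxyphenyl]-9-hydroxy-2,8-bis(4-methoxyphenyl)-3,4,8,9-tetrahydro-2H,10H-pyrano[2,3-f]chromen-10-one (8-aryl cis to 9-OH) | COc1ccc(cc1)[C@@H]1CCc2c(OCc3ccccc3)cc3O[C@@H](c4ccc(OC)cc4)[C@](O)(c4c(OCc5ccccc5)cc(OC)cc4OC)C(=O)c3c2O1 | intermediate
16 | (2S,8S,9R)-5,9-dihydroxy-9-(2-hydroxy-4,6-dimethoxyphenyl)-2,8-bis(4-methoxyphenyl)-3,4,8,9-tetrahydro-2H,10H-pyrano[2,3-f]chromen-10-one | COc1ccc(cc1)[C@@H]1CCc2c(O)cc3O[C@@H](c4ccc(OC)cc4)[C@](O)(c4c(O)cc(OC)cc4OC)C(=O)c3c2O1 | intermediate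
17 | [(2S,8S,9S)-5,9-dihydroxy-2,8-bis(4-methoxyphenyl)-3,4,8,9-tetrahydro-2H-furo[2,3-h]chromen-9-yl](2-hydroxy-4,6-dimethoxyphenyl)methanone (8-aryl cis to 9-OH, trans to the aroyl group) | COc1ccc(cc1)[C@@H]1CCc2c(O)cc3O[C@@H](c4ccc(OC)cc4)[C@](O)(C(=O)c4c(O)cc(OC)cc4OC)c3c2O1 | intermediate
18 | CNP0251458.2 (flavan C2 S; anisyl-bearing oxolane carbon S; carbinol carbon R; spiro carbon S; chromanone and oxolane cis-fused) | COc1ccc([C@@H]2CCC3=C(O2)[C@]24Oc5cc(OC)cc(OC)c5C(=O)[C@@]2(O)[C@H](c2ccc(OC)cc2)OC4=CC3=O)cc1 | target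

**Step count and risks**

Total step count: 12. Longest linear sequence: 9 steps (steps 1, 2, 3, 4, 8, 9, 10, 11, 12, from 1).

Step 11. What may go wrong: the Lewis acid ionises the p-methoxybenzylic C8–O7 bond (loss of configuration at C8) or dehydrates the ortho-hydroxybenzylic tertiary alcohol instead of promoting the 1,2-shift, or the ketol equilibrium stops short of 17. Fallback: the order of dearomatisation and contraction is reversed. Diol 16 is oxidised with PhI(OAc)2 in (CF3)2CHOH at 0 °C, so that the phenol of the C9 aryl group adds to C10a (para to the 5-OH; oxidative spirocyclisation of a para-acylphenol, as in grisan syntheses) and gives the bridged spirodienone F1, in which the C10 ketone is the one-atom bridge of a bicyclo[3.3.1] core. NaOMe (cat.) in MeOH at rt should then trigger the strain-releasing α-ketol shift of C8 from C9 to C10 (the aglain-to-rocaglate type of contraction), which gives 18 directly. This fallback sets out from 16 and comes back at 18.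

Step 9. What may go wrong: the hindered Breslow intermediate adds too slowly to the di-ortho-substituted aryl ketone, reversible aldol closure of the ketone enolate onto the aldehyde takes over, or the epimers are selected incompletely. Fallback: the C9–C10 bond is made reductively instead of by carbene catalysis. Keto aldehyde 14 is cyclised with Bu3SnH and AIBN in benzene at 80 °C (tin-ketyl radical pinacol cyclisation: the O-stannyl ketyl of the aldehyde adds to the ketone carbon) to the cis-9,10-diol F2. The diastereomers arising from the two ether-carbon epimers are separated by chromatography, and the secondary benzylic alcohol of F2 is oxidised with Dess–Martin periodinane (CH2Cl2, NaHCO3, rt) to 15. This fallback sets out from 14 and comes back at 15.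

Step 3. What may go wrong: formylation occurs at C6 between the two benzyloxy groups, or the acidic medium opens the p-methoxybenzylic pyran ring. Fallback: the aldehyde is introduced through a halide. Ether 5 is brominated with NBS in CH2Cl2 at −78 °C (C8-selective bromination, known for 5,7-di-O-benzylflavans) to the 8-bromide F3; bromine–lithium exchange with n-BuLi in THF at −78 °C gives the aryllithium F4, which is quenched with DMF to give 7. This fallback sets out from 5 and comes back at 7.

**Further compounds**

F1 | step 11 | bridged spirodienone from oxidative cyclisation of 16 (bicyclo[3.3.1] core, C10 ketone as one-atom bridge) | COc1ccc(cc1)[C@@H]1CCC2=C(O1)[C@]34Oc5cc(OC)cc(OC)c5[C@](O)(C3=O)[C@H](c3ccc(OC)cc3)OC4=CC2=O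
F2 | step 9 | cis-9,10-diol from pinacol cyclisation of 14 | COc1ccc(cc1)[C@@H]1CCc2c(OCc3ccccc3)cc3O[C@@H](c4ccc(OC)cc4)[C@](O)(c4c(OCc5ccccc5)cc(OC)cc4OC)[C@@H](O)c3c2O1
F3 | step 3 | (2S)-5,7-bis(benzyloxy)-8-bromo-2-(4-methoxyphenyl)chroman | COc1ccc(cc1)[C@@H]1CCc2c(OCc3ccccc3)cc(OCc3ccccc3)c(Br)c2O1
F4 | step 3 | [(2S)-5,7-bis(benzyloxy)-2-(4-methoxyphenyl)chroman-8-yl]lithium | COc1ccc(cc1)[C@@H]1CCc2c(OCc3ccccc3)cc(OCc3ccccc3)c([Li])c2O1
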